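## Retrosynthetic overview

1. The target is cut at the CH2 bridge: Michael addition of the pyrone of naphthalene fragment 25 to the 3-methylene-pyrandione released from Mannich base 26 of tetralone fragment 23. Fragment 25 is simply acid-dehydrated 23.
2. The pyranone of 23 is grown on aldehyde 14 by a vinylogous Mukaiyama aldol, oxidation and acylketene cyclisation.
3. C3 and C4 come from a hydroxyl-directed syn-epoxidation of dihydronaphthalenol 8 and a trans-diaxial vinyl opening at C4. The C1 carbinol relays chirality and is then oxidised to the ketone.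
4. Alcohol 8 comes from ring-closing metathesis of 7, which is made from (R)-aryl oxirane 5 (hydrolytic kinetic resolution) and a 1-phenylvinyl Grignard reagent.
5. Ring order: carbocycle of the tetralin (metathesis), transient oxirane, pyranone, second benzenoid ring of the naphthalene (dehydration of part of 23), methylene bridge last.

Assumption: 2-bromo-6-hydroxybenzaldehyde, (1-phenylethenyl)magnesium bromide solution and 2,2,6-trimethyl-4H-1,3-dioxin-4-one are bought; compound 23 is divided between steps 18 and 19.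

## Route

Step 1
Reactants: 1 2-bromo-6-hydroxybenzaldehyde
Product: 2 2-(benzyloxy)-6-bromobenzaldehyde
Conditions: BnBr (1.1 equiv), K2CO3 (1.5 equiv), DMF, rt
Reagents that add atoms: benzyl bromide, BrCc1ccccc1
Why: Williamson ether synthesis on the acidic phenol gives a benzyl ether that survives the organometallic, oxidative and Lewis-acid steps and is removed late by hydrogenolysis.

Step 2
Reactants: 2 2-(benzyloxy)-6-bromobenzaldehyde
Product: 3 2-(benzyloxy)-6-ethenylbenzaldehyde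
Conditions: Bu3SnCH=CH2 (1.2 equiv), Pd(PPh3)4 (5 mol %), toluene, 100 °C
Reagents that add atoms: tributyl(ethenyl)stannane, C=C[Sn](CCCC)(CCCC)CCCC
Why: Stille coupling of an aryl bromide runs under neutral conditions that leave the aldehyde untouched.

Step 3
Reactants: 3 2-(benzyloxy)-6-ethenylbenzaldehyde
Product: 4 rac-2-[2-(benzyloxy)-6-ethenylphenyl]oxirane
Conditions: Me3S+ I− (1.3 equiv), NaH (1.3 equiv), DMSO–THF, 0 °C → rt
Reagents that add atoms: trimethylsulfonium iodide, C[S+](C)C.[I-]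
Why: Corey–Chaykovsky epoxidation, in which the sulfonium ylide adds to the aldehyde and the betaine closes to the terminal oxirane (racemic, resolved in the next step).

Step 4
Reactants: 4 rac-2-[2-(benzyloxy)-6-ethenylphenyl]oxirane
Product: 5 (2R)-2-[2-(benzyloxy)-6-ethenylphenyl]oxirane
Conditions: (R,R)-(salen)Co(OAc) (trivalent cobalt, 1 mol %), H2O (0.55 equiv), THF, 0 °C → rt, 36 h; chromatography on Et3N-washed silica
Reagents that add atoms: none
Why: Jacobsen hydrolytic kinetic resolution, in which the (R,R)-catalyst hydrolyses the (S)-oxirane at its terminal carbon and leaves the (R)-oxirane in ≥99% ee, setting the one stereocentre from which all others are relayed.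

Step 5
Reactants: 5 (2R)-2-[2-(benzyloxy)-6-ethenylphenyl]oxirane; 6 (1-phenylethenyl)magnesium bromide
Product: 7 (1S)-1-[2-(benzyloxy)-6-ethenylphenyl]-3-phenylbut-3-en-1-ol
Conditions: 6 (1.5 equiv), CuI (10 mol %), THF, −40 → −10 °C; aq. NH4Cl
Reagents that add atoms: none
Why: Copper-catalysed Grignard opening of the epoxide (SN2) occurs at the unhindered terminal carbon, so the benzylic stereocentre is untouched (R to S is only a priority change).

Step 6
Reactants: 7 (1S)-1-[2-(benzyloxy)-6-ethenylphenyl]-3-phenylbut-3-en-1-ol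
Product: 8 (1S)-8-(benzyloxy)-3-phenyl-1,2-dihydronaphthalen-1-ol
Conditions: second-generation Grubbs catalyst (H2IMes)(PCy3)Cl2Ru=CHPh (5 mol %), CH2Cl2 (5 mM), 40 °C; Et3N-washed silica
Reagents that add atoms: none
Why: Ring-closing metathesis of the styrene with the 1,1-disubstituted alkene closes a six-membered ring with loss of ethene and gives the conjugated trisubstituted C3=C4 alkene.

Step 7
Reactants: 8 (1S)-8-(benzyloxy)-3-phenyl-1,2-dihydronaphthalen-1-ol
Product: 9 (1S,3S,4S)-8-(benzyloxy)-3,4-epoxy-3-phenyl-1,2,3,4-tetrahydronaphthalen-1-ol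
Conditions: t-BuOOH (1.5 equiv, decane), VO(acac)2 (5 mol %), CH2Cl2, 0 °C → rt
Reagents that add atoms: tert-butyl hydroperoxide, CC(C)(C)OO
Why: Hydroxyl-directed vanadium-catalysed epoxidation of a cyclic homoallylic alcohol, in which the vanadate ester of the pseudoaxial C1 oxygen (pushed axial by the peri benzyloxy group) delivers oxygen to the alkene face cis to that hydroxyl, fixing C3 and C4.

Step 8
Reactants: 9 (1S,3S,4S)-8-(benzyloxy)-3,4-epoxy-3-phenyl-1,2,3,4-tetrahydronaphthalen-1-ol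
Product: 10 (1S,3R,4R)-8-(benzyloxy)-4-ethenyl-3-phenyl-1,2,3,4-tetrahydronaphthalene-1,3-diol
Conditions: CH2=CHMgBr (5 equiv), CuI (20 mol %), THF, −40 → −10 °C; aq. NH4Cl
Reagents that add atoms: ethenylmagnesium bromide, C=C[Mg]Br
Why: Copper-mediated SN2 epoxide opening goes trans-diaxially (Fürst–Plattner) at the secondary benzylic C4 with inversion, placing the vinyl group trans to the C3 oxygen and cis to phenyl while the tertiary C3–O bond is not touched.

Step 9
Reactants: 10 (1S,3R,4R)-8-(benzyloxy)-4-ethenyl-3-phenyl-1,2,3,4-tetrahydronaphthalene-1,3-diol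
Product: 11 (3R,4R)-8-(benzyloxy)-4-ethenyl-3-hydroxy-3-phenyl-3,4-dihydronaphthalen-1(2H)-one
Conditions: Dess–Martin periodinane (1.2 equiv), pyridine (3 equiv), CH2Cl2, 0 °C → rt
Reagents that add atoms: none
Why: Dess–Martin oxidation takes only the secondary benzylic alcohol (the tertiary one cannot be oxidised), installing the C1 ketone and erasing the relay stereocentre under near-neutral conditions that do not dehydrate the β-hydroxy ketone.

Step 10
Reactants: 11 (3R,4R)-8-(benzyloxy)-4-ethenyl-3-hydroxy-3-phenyl-3,4-dihydronaphthalen-1(2H)-one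
Product: 12 (3R,4R)-8-(benzyloxy)-4-ethenyl-3-phenyl-3-[(triethylsilyl)oxy]-3,4-dihydronaphthalen-1(2H)-one
Conditions: Et3SiOTf (1.5 equiv), 2,6-lutidine (3 equiv), CH2Cl2, −78 → 0 °C
Reagents that add atoms: triethylsilyl trifluoromethanesulfonate, CC[Si](CC)(CC)OS(=O)(=O)C(F)(F)F
Why: Silyl triflate silylation of the hindered tertiary alcohol blocks retro-aldol cleavage, dehydration and later capture of the acylketene by this hydroxyl.

Step 11
Reactants: 12 (3R,4R)-8-(benzyloxy)-4-ethenyl-3-phenyl-3-[(triethylsilyl)oxy]-3,4-dihydronaphthalen-1(2H)-one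
Product: 14 (1R,2R)-5-(benzyloxy)-4-oxo-2-phenyl-2-[(triethylsilyl)oxy]-1,2,3,4-tetrahydronaphthalene-1-carbaldehyde, via secondary ozonide 13 (not isolated)
Conditions: O3, CH2Cl2, −78 °C (Sudan Red end point); PPh3 (1.5 equiv), −78 °C → rt; used crude
Reagents that add atoms: ozone, [O-][O+]=O
Why: Ozonolysis with reductive work-up cleaves the only alkene to the aldehyde without base, so the α-aryl stereocentre is not epimerised.

Step 12
Reactants: 15 2,2,6-trimethyl-4H-1,3-dioxin-4-one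
Product: 17 [(2,2-dimethyl-6-methylidene-6H-1,3-dioxin-4-yl)oxy]trimethylsilane, via lithium dienolate 16 (not isolated)
Conditions: LiN(i-Pr)2 (1.1 equiv), THF, −78 °C; Me3SiCl (1.3 equiv), −78 → 0 °C
Reagents that add atoms: chlorotrimethylsilane, C[Si](C)(C)Cl
Why: Kinetic γ-deprotonation of the vinylogous ester and O-silylation give the silyl dienol ether needed for a base-free aldol.

Step 13
Reactants: 14 (1R,2R)-5-(benzyloxy)-4-oxo-2-phenyl-2-[(triethylsilyl)oxy]-1,2,3,4-tetrahydronaphthalene-1-carbaldehyde; 17 [(2,2-dimethyl-6-methylidene-6H-1,3-dioxin-4-yl)oxy]trimethylsilane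
Product: 18 6-{2-[(1S,2R)-5-(benzyloxy)-4-oxo-2-phenyl-2-[(triethylsilyl)oxy]-1,2,3,4-tetrahydronaphthalen-1-yl]-2-hydroxyethyl}-2,2-dimethyl-4H-1,3-dioxin-4-one (both carbinol epimers)
Conditions: 17 (2 equiv), BF3·OEt2 (1.2 equiv), CH2Cl2, −78 °C; aq. NaHCO3
Reagents that add atoms: none
Why: Vinylogous Mukaiyama aldol addition at the γ-carbon is chemoselective for the aldehyde over the aryl ketone and needs no base, so C4 keeps its configuration, and the new carbinol centre is irrelevant because it is oxidised next.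

Step 14
Reactants: 18 6-{2-[(1S,2R)-5-(benzyloxy)-4-oxo-2-phenyl-2-[(triethylsilyl)oxy]-1,2,3,4-tetrahydronaphthalen-1-yl]-2-hydroxyethyl}-2,2-dimethyl-4H-1,3-dioxin-4-one
Product: 19 6-{2-[(1R,2R)-5-(benzyloxy)-4-oxo-2-phenyl-2-[(triethylsilyl)oxy]-1,2,3,4-tetrahydronaphthalen-1-yl]-2-oxoethyl}-2,2-dimethyl-4H-1,3-dioxin-4-one
Conditions: Dess–Martin periodinane (1.5 equiv), CH2Cl2, 0 °C → rt
Reagents that add atoms: none
Why: Dess–Martin oxidation of the secondary alcohol gives the ketone under non-basic conditions, converging both epimers.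

Step 15
Reactants: 19 6-{2-[(1R,2R)-5-(benzyloxy)-4-oxo-2-phenyl-2-[(triethylsilyl)oxy]-1,2,3,4-tetrahydronaphthalen-1-yl]-2-oxoethyl}-2,2-dimethyl-4H-1,3-dioxin-4-one
Product: 21 (3R,4S)-8-(benzyloxy)-4-(4-hydroxy-2-oxo-2H-pyran-6-yl)-3-phenyl-3-[(triethylsilyl)oxy]-3,4-dihydronaphthalen-1(2H)-one, via acylketene 20 (not isolated)
Conditions: toluene, 110 °C, 45 min
Reagents that add atoms: none
Why: Thermal retro-[4+2] loss of acetone gives an acylketene that is trapped by the enol oxygen of the neighbouring ketone (intramolecular O-acylation) to form the 4-hydroxy-2-pyranone under neutral conditions.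

Step 16
Reactants: 21 (3R,4S)-8-(benzyloxy)-4-(4-hydroxy-2-oxo-2H-pyran-6-yl)-3-phenyl-3-[(triethylsilyl)oxy]-3,4-dihydronaphthalen-1(2H)-one
Product: 22 (3R,4S)-8-hydroxy-4-(4-hydroxy-2-oxo-2H-pyran-6-yl)-3-phenyl-3-[(triethylsilyl)oxy]-3,4-dihydronaphthalen-1(2H)-one
Conditions: H2 (1 atm), 10% Pd/C, EtOAc, rt, stopped at full conversion
Reagents that add atoms: none
Why: Hydrogenolysis of the aryl benzyl ether is much faster than reduction of the hindered pyranone or the aryl ketone, and the silylated tertiary benzylic oxygen is inert.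

Step 17
Reactants: 22 (3R,4S)-8-hydroxy-4-(4-hydroxy-2-oxo-2H-pyran-6-yl)-3-phenyl-3-[(triethylsilyl)oxy]-3,4-dihydronaphthalen-1(2H)-one
Product: 23 (3R,4R)-3,8-dihydroxy-4-(4-hydroxy-2-oxo-2H-pyran-6-yl)-3-phenyl-3,4-dihydronaphthalen-1(2H)-one
Conditions: HF·pyridine, pyridine, THF, 0 °C → rt
Reagents that add atoms: none
Why: Buffered fluoride desilylation frees the tertiary alcohol without the strong acid or base that would dehydrate or cleave the β-hydroxy ketone.

Step 18
Reactants: 23 (3R,4R)-3,8-dihydroxy-4-(4-hydroxy-2-oxo-2H-pyran-6-yl)-3-phenyl-3,4-dihydronaphthalen-1(2H)-one (about 45% of the material)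
Product: 25 6-(4,5-dihydroxy-2-phenylnaphthalen-1-yl)-4-hydroxy-2H-pyran-2-one, via 4H-naphthalenone tautomer 24 (not isolated)
Conditions: p-TsOH·H2O (0.2 equiv), 1,4-dioxane, 70 °C
Reagents that add atoms: none
Why: Acid-catalysed dehydration of the tertiary benzylic β-hydroxy ketone (aldol-condensation-type elimination) followed by keto–enol tautomerisation is driven by aromatisation, and both stereocentres are deliberately destroyed.

Step 19
Reactants: 23 (3R,4R)-3,8-dihydroxy-4-(4-hydroxy-2-oxo-2H-pyran-6-yl)-3-phenyl-3,4-dihydronaphthalen-1(2H)-one (about 55% of the material)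
Product: 26 (3R,4R)-4-{3-[(dimethylamino)methyl]-4-hydroxy-2-oxo-2H-pyran-6-yl}-3,8-dihydroxy-3-phenyl-3,4-dihydronaphthalen-1(2H)-one
Conditions: Eschenmoser's salt (1.05 equiv), i-Pr2NEt (1.0 equiv), MeCN, 0 °C → rt; isolated by trituration as the zwitterion
Reagents that add atoms: N,N-dimethylmethyleneiminium iodide, C=[N+](C)C.[I-]
Why: Mannich reaction at pyranone C3, the only strongly nucleophilic carbon, since the chelated phenol on the acyl-deactivated ring and the ketone α-carbon do not compete at 0 °C.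

Step 20
Reactants: 26 (3R,4R)-4-{3-[(dimethylamino)methyl]-4-hydroxy-2-oxo-2H-pyran-6-yl}-3,8-dihydroxy-3-phenyl-3,4-dihydronaphthalen-1(2H)-one; 25 6-(4,5-dihydroxy-2-phenylnaphthalen-1-yl)-4-hydroxy-2H-pyran-2-one
Product: 28 wailupemycin I, via 3-methylenepyrandione 27 (not isolated)
Conditions: 25 (1.3 equiv), MeCN–1,4-dioxane (1:1), 60 °C, N2 sweep; reversed-phase chromatography
Reagents that add atoms: none
Why: Thermal retro-Mannich loss of dimethylamine from the zwitterion unmasks the 3-methylene-pyran-2,4-dione, which undergoes intermolecular Michael addition by the pyronate carbon of 25 (an enolate far more nucleophilic than the neutral naphthols) to form the CH2 bridge; no stereocentre is formed and C3/C4 are untouched in this self-buffered medium.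

## Compound list

1 | 2-bromo-6-hydroxybenzaldehyde | O=Cc1c(O)cccc1Br | starting material
2 | 2-(benzyloxy)-6-bromobenzaldehyde | O=Cc1c(Br)cccc1OCc1ccccc1 | intermediate
3 | 2-(benzyloxy)-6-ethenylbenzaldehyde | O=Cc1c(C=C)cccc1OCc1ccccc1 | intermediate
4 | rac-2-[2-(benzyloxy)-6-ethenylphenyl]oxirane | C=Cc1cccc(OCc2ccccc2)c1C1CO1 | intermediate
5 | (2R)-2-[2-(benzyloxy)-6-ethenylphenyl]oxirane | C=Cc1cccc(OCc2ccccc2)c1[C@@H]1CO1 | intermediate
6 | (1-phenylethenyl)magnesium bromide | C=C([Mg]Br)c1ccccc1 | starting material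
7 | (1S)-1-[2-(benzyloxy)-6-ethenylphenyl]-3-phenylbut-3-en-1-ol | C=Cc1cccc(OCc2ccccc2)c1[C@@H](O)CC(=C)c1ccccc1 | intermediate
8 | (1S)-8-(benzyloxy)-3-phenyl-1,2-dihydronaphthalen-1-ol | O[C@H]1CC(c2ccccc2)=Cc2cccc(OCc3ccccc3)c21 | intermediate
9 | (1S,3S,4S)-8-(benzyloxy)-3,4-epoxy-3-phenyl-1,2,3,4-tetrahydronaphthalen-1-ol (oxirane oxygen cis to the 1-hydroxyl) | O[C@H]1C[C@@]2(c3ccccc3)O[C@H]2c2cccc(OCc3ccccc3)c21 | intermediate
10 | (1S,3R,4R)-8-(benzyloxy)-4-ethenyl-3-phenyl-1,2,3,4-tetrahydronaphthalene-1,3-diol (hydroxyls cis, ethenyl trans to the 3-hydroxyl) | O[C@H]1C[C@](O)(c2ccccc2)[C@H](C=C)c2cccc(OCc3ccccc3)c21 | intermediate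
11 | (3R,4R)-8-(benzyloxy)-4-ethenyl-3-hydroxy-3-phenyl-3,4-dihydronaphthalen-1(2H)-one | O=C1C[C@](O)(c2ccccc2)[C@H](C=C)c2cccc(OCc3ccccc3)c21 | intermediate
12 | (3R,4R)-8-(benzyloxy)-4-ethenyl-3-phenyl-3-[(triethylsilyl)oxy]-3,4-dihydronaphthalen-1(2H)-one | O=C1C[C@](O[Si](CC)(CC)CC)(c2ccccc2)[C@H](C=C)c2cccc(OCc3ccccc3)c21 | intermediate
13 | (3R,4R)-8-(benzyloxy)-3-phenyl-3-[(triethylsilyl)oxy]-4-(1,2,4-trioxolan-3-yl)-3,4-dihydronaphthalen-1(2H)-one (secondary ozonide, both epimers at the trioxolane carbon) | O=C1C[C@](O[Si](CC)(CC)CC)(c2ccccc2)[C@H](C2OCOO2)c2cccc(OCc3ccccc3)c21 | intermediate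
14 | (1R,2R)-5-(benzyloxy)-4-oxo-2-phenyl-2-[(triethylsilyl)oxy]-1,2,3,4-tetrahydronaphthalene-1-carbaldehyde | O=C1C[C@](O[Si](CC)(CC)CC)(c2ccccc2)[C@H](C=O)c2cccc(OCc3ccccc3)c21 | intermediate
15 | 2,2,6-trimethyl-4H-1,3-dioxin-4-one | CC1=CC(=O)OC(C)(C)O1 | starting material
16 | lithium 2,2-dimethyl-6-methylidene-6H-1,3-dioxin-4-olate (lithium dienolate) | C=C1C=C([O-])OC(C)(C)O1.[Li+] | intermediate
17 | [(2,2-dimethyl-6-methylidene-6H-1,3-dioxin-4-yl)oxy]trimethylsilane | C=C1C=C(O[Si](C)(C)C)OC(C)(C)O1 | intermediate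
18 | 6-{2-[(1S,2R)-5-(benzyloxy)-4-oxo-2-phenyl-2-[(triethylsilyl)oxy]-1,2,3,4-tetrahydronaphthalen-1-yl]-2-hydroxyethyl}-2,2-dimethyl-4H-1,3-dioxin-4-one (both carbinol epimers; 1S is a priority change only) | O=C1C[C@](O[Si](CC)(CC)CC)(c2ccccc2)[C@H](C(O)CC2=CC(=O)OC(C)(C)O2)c2cccc(OCc3ccccc3)c21 | intermediate
19 | 6-{2-[(1R,2R)-5-(benzyloxy)-4-oxo-2-phenyl-2-[(triethylsilyl)oxy]-1,2,3,4-tetrahydronaphthalen-1-yl]-2-oxoethyl}-2,2-dimethyl-4H-1,3-dioxin-4-one | O=C1C[C@](O[Si](CC)(CC)CC)(c2ccccc2)[C@H](C(=O)CC2=CC(=O)OC(C)(C)O2)c2cccc(OCc3ccccc3)c21 | intermediate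
20 | 5-[(1R,2R)-5-(benzyloxy)-4-oxo-2-phenyl-2-[(triethylsilyl)oxy]-1,2,3,4-tetrahydronaphthalen-1-yl]pent-1-ene-1,3,5-trione (acylketene) | O=C1C[C@](O[Si](CC)(CC)CC)(c2ccccc2)[C@H](C(=O)CC(=O)C=C=O)c2cccc(OCc3ccccc3)c21 | intermediate
21 | (3R,4S)-8-(benzyloxy)-4-(4-hydroxy-2-oxo-2H-pyran-6-yl)-3-phenyl-3-[(triethylsilyl)oxy]-3,4-dihydronaphthalen-1(2H)-one (4S is a priority change caused by silicon; geometry unchanged) | O=C1C[C@](O[Si](CC)(CC)CC)(c2ccccc2)[C@H](c2cc(O)cc(=O)o2)c2cccc(OCc3ccccc3)c21 | intermediate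
22 | (3R,4S)-8-hydroxy-4-(4-hydroxy-2-oxo-2H-pyran-6-yl)-3-phenyl-3-[(triethylsilyl)oxy]-3,4-dihydronaphthalen-1(2H)-one | O=C1C[C@](O[Si](CC)(CC)CC)(c2ccccc2)[C@H](c2cc(O)cc(=O)o2)c2cccc(O)c21 | intermediate
23 | (3R,4R)-3,8-dihydroxy-4-(4-hydroxy-2-oxo-2H-pyran-6-yl)-3-phenyl-3,4-dihydronaphthalen-1(2H)-one | O=C1C[C@](O)(c2ccccc2)[C@H](c2cc(O)cc(=O)o2)c2cccc(O)c21 | intermediate
24 | (4S)-8-hydroxy-4-(4-hydroxy-2-oxo-2H-pyran-6-yl)-3-phenylnaphthalen-1(4H)-one | O=C1C=C(c2ccccc2)[C@H](c2cc(O)cc(=O)o2)c2cccc(O)c21 | intermediate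
25 | 6-(4,5-dihydroxy-2-phenylnaphthalen-1-yl)-4-hydroxy-2H-pyran-2-one | O=c1cc(O)cc(-c2c(-c3ccccc3)cc(O)c3c(O)cccc23)o1 | intermediate
26 | (3R,4R)-4-{3-[(dimethylamino)methyl]-4-hydroxy-2-oxo-2H-pyran-6-yl}-3,8-dihydroxy-3-phenyl-3,4-dihydronaphthalen-1(2H)-one | O=C1C[C@](O)(c2ccccc2)[C@H](c2cc(O)c(CN(C)C)c(=O)o2)c2cccc(O)c21 | intermediate
27 | (3R,4R)-3,8-dihydroxy-4-(3-methylidene-2,4-dioxo-3,4-dihydro-2H-pyran-6-yl)-3-phenyl-3,4-dihydronaphthalen-1(2H)-one | O=C1C[C@](O)(c2ccccc2)[C@H](C2=CC(=O)C(=C)C(=O)O2)c2cccc(O)c21 | intermediate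
28 | wailupemycin I, (3R,4R)-4-(3-{[6-(4,5-dihydroxy-2-phenylnaphthalen-1-yl)-4-hydroxy-2-oxo-2H-pyran-3-yl]methyl}-4-hydroxy-2-oxo-2H-pyran-6-yl)-3,8-dihydroxy-3-phenyl-3,4-dihydronaphthalen-1(2H)-one | O=C1C[C@](O)(c2ccccc2)[C@H](c2cc(O)c(Cc3c(O)cc(-c4c(-c5ccccc5)cc(O)c5c(O)cccc45)oc3=O)c(=O)o2)c2cccc(O)c21 | target

## Step count and risks

Total steps: 20. Longest linear sequence: 18 (steps 1–11, 13–17, then 19 and 20; the path through step 18 is equally long).

Most likely to fail: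

Step 7 (directed epoxidation). The dihydronaphthalenol can aromatise or be oxidised at the benzylic carbinol, and face selectivity rests on vanadium delivery. The fallback sets out from 8 and fixes the face by a covalent tether: Boc2O and DMAP give tert-butyl (1S)-8-(benzyloxy)-3-phenyl-1,2-dihydronaphthalen-1-yl carbonate F1. IBr in toluene at −80 °C then closes the carbonate oxygen onto C3 from the face of the C1 oxygen with iodine entering C4 anti, giving the cyclic iodocarbonate (1S,3S,4R)-8-(benzyloxy)-4-iodo-3-phenyl-1,2,3,4-tetrahydronaphthalene-1,3-diyl carbonate F2. K2CO3 in MeOH cleaves the carbonate and the freed C3 alkoxide displaces iodide, which returns the route to 9.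

Step 8 (vinyl transfer to the hindered diaryl epoxide). Magnesium or copper Lewis acidity may trigger Meinwald rearrangement or attack at C3. The fallback sets out from 9 and uses a small, salt-free sp nucleophile: lithium acetylide–ethylenediamine complex (LiC≡CH·H2NCH2CH2NH2) in DMSO at rt opens C4 by SN2 to give (1S,3R,4R)-8-(benzyloxy)-4-ethynyl-3-phenyl-1,2,3,4-tetrahydronaphthalene-1,3-diol F3. Semihydrogenation over Lindlar catalyst (Pd/CaCO3 poisoned with Pb(OAc)2, quinoline, H2, EtOAc) turns ethynyl into ethenyl and returns the route to 10.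

Step 20 (final union). Mannich base 26 carries the fragile β-hydroxy ketone and may dehydrate or scramble to homodimers before it is trapped. The fallback reverses the roles and sets out from 25: Eschenmoser's salt and i-Pr2NEt in MeCN at 0 °C give 3-[(dimethylamino)methyl]-6-(4,5-dihydroxy-2-phenylnaphthalen-1-yl)-4-hydroxy-2H-pyran-2-one F4, the pyranone enol reacting ahead of the naphthol carbons. Warming F4 with 23 (1.3 equiv) in MeCN at 50 °C releases dimethylamine to form 6-(4,5-dihydroxy-2-phenylnaphthalen-1-yl)-3-methylidene-2H-pyran-2,4(3H)-dione F5 (not isolated). The pyronate of 23, now only a nucleophile, adds to it in a Michael reaction and the route returns at 28.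

## Further compounds

F1 | step 7 | tert-butyl (1S)-8-(benzyloxy)-3-phenyl-1,2-dihydronaphthalen-1-yl carbonate | CC(C)(C)OC(=O)O[C@H]1CC(c2ccccc2)=Cc2cccc(OCc3ccccc3)c21
F2 | step 7 | (1S,3S,4R)-8-(benzyloxy)-4-iodo-3-phenyl-1,2,3,4-tetrahydronaphthalene-1,3-diyl carbonate (cyclic carbonate bridging O1 and O3, iodine trans to O3) | O=C1O[C@H]2C[C@](O1)(c1ccccc1)[C@H](I)c1cccc(OCc3ccccc3)c12
F3 | step 8 | (1S,3R,4R)-8-(benzyloxy)-4-ethynyl-3-phenyl-1,2,3,4-tetrahydronaphthalene-1,3-diol | O[C@H]1C[C@](O)(c2ccccc2)[C@H](C#C)c2cccc(OCc3ccccc3)c21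
F4 | step 20 | 3-[(dimethylamino)methyl]-6-(4,5-dihydroxy-2-phenylnaphthalen-1-yl)-4-hydroxy-2H-pyran-2-one | CN(C)Cc1c(O)cc(-c2c(-c3ccccc3)cc(O)c3c(O)cccc23)oc1=O
F5 | step 20 | 6-(4,5-dihydroxy-2-phenylnaphthalen-1-yl)-3-methylidene-2H-pyran-2,4(3H)-dione | C=C1C(=O)C=C(-c2c(-c3ccccc3)cc(O)c3c(O)cccc23)OC1=O
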